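## Plan

Cuts, in retrosynthetic order: the oxirane oxygen on C3/C4, the two angelate O–acyl bonds at C6 and C8, the C7–C8 bond, and last C1–C6 and C2–C3 of the carbocycle.
Enabling feature: the oxygens on C3 and C6 sit 1,4 across the six-membered ring, on the same face as C7 (on C1) and as the oxygens on C4 and C5, and the methyl group is on C4. This is the footprint of an exo-substituted 7-oxabicyclo[2.2.1]heptene built from 3-methylfuran (C3–C6 plus oxygen) and an acrylate (C1, C2, C7).
Forward order: carbocycle and oxygen bridge form together. Exo hydroboration, oxidation to the C5 ketone and beta-elimination open the bridge at C3 and keep oxygen on C6. C7 becomes an enol triflate and is joined to a C8–C11 aldehyde, both angelates go on in one step, and the oxirane closes last.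
Stereochemistry: C1 and C6 come from the exo cycloaddition opposite the auxiliary-shielded acrylate face, C5 from a substrate-controlled Luche reduction, and C8 from a reagent-controlled CBS reduction. C10 comes from (S)-alpha-hydroxy-gamma-butyrolactone (malic acid pool), and C3/C4 from the C5–OH-directed epoxidation.

Key step: step 2

Numbering used throughout: ring C1 (bears the chain), C2 (CH2), C3, C4 (bears CH3), C5, C6; chain C7 (=CH2), C8, C9, C10, C11. "Top face" is the ring face that carries C7. The target is (1R,3R,4S,5S,6S,8S,10S). C1 reads S in 6–17 and R from 23 on, and C5 reads R in 12–30 and S in 31. These changes come only from CIP priorities; nothing inverts.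

Assumption: ZnI2 is taken to bind imide 4 through both carbonyl oxygens (s-cis acrylate), as divalent zinc halides do with such imides. With one-point binding the facial bias would be small, and step 2 would rest on separation and recycling alone.

## Route

Step 1
Reactants: 1 (R)-4-benzyloxazolidin-2-one; 2 acryloyl chloride
Product: 4 (R)-3-acryloyl-4-benzyloxazolidin-2-one, via bromomagnesium oxazolidinonide 3 (not isolated)
Conditions: MeMgBr (1.0 equiv), THF, 0 °C; then 2 (1.2 equiv), −78 → 0 °C
Reagents that add atoms: none
Why: N-acylation of the bromomagnesium salt of an oxazolidinone with an acid chloride is the standard entry to acrylate imides, the magnesium counter-ion suppresses the anionic polymerisation seen with lithium salts, and no stereocentre is touched.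

Step 2
Reactants: 4 (R)-3-acryloyl-4-benzyloxazolidin-2-one; 5 3-methylfuran
Product: 6 exo imide (4R)-4-benzyl-3-{[(1R,2S,4R)-5-methyl-7-oxabicyclo[2.2.1]hept-5-en-2-yl]carbonyl}oxazolidin-2-one
Conditions: ZnI2 (0.3 equiv), 5 (8 equiv, no further solvent), dark, 25 °C, several days; SiO2, then crystallisation; remaining adducts: PhMe, 100 °C, back to 4 + 5
Reagents that add atoms: none
Why: ZnI2 chelates the two imide carbonyls of 4, lowers the acrylate LUMO and triggers a concerted, asynchronous [4+2] cycloaddition, the closest known reaction type being the reversible Lewis-acid-promoted Diels–Alder reaction of furans with acrylates and N-acryloyl oxazolidinones. The six-membered carbocycle closes by suprafacial cycloaddition across the furan 2,5-positions, C2–C3 forming ahead of C1–C6, and the furan oxygen thereby becomes the one-atom bridge, so that oxygen is necessarily cis on C3 and C6. Regiochemistry is a kinetic matter: the furan carbon next to the methyl group carries the largest HOMO coefficient and bonds to the acrylate CH2, which places methyl (C4) and acyl (C1) 1,4, and Lewis-acid activation sharpens this preference. C1 relative to the bridge follows from orientation: endo adducts of furans revert faster than exo adducts, so on standing the mixture shifts towards the more stable exo series with C7 on the side of the oxygen. The absolute sense of C1, C3 and C6 follows from the acrylate face: in the s-cis chelate the benzyl group of the (R)-auxiliary covers the face that would lead to the mirror-image ring, which is the reason for choosing the (R)- rather than the (S)-oxazolidinone, and the auxiliary also makes the other exo diastereomer separable. Because full equilibration would wash out both kinetic preferences, the run is stopped once the endo share has levelled off, 6 is taken out by chromatography and crystallisation, and all other adducts are cracked back to 4 and 5 and resubmitted.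

Step 3
Reactants: 6 exo imide
Product: 7 (1R,2S,4R)-N-methoxy-N,5-dimethyl-7-oxabicyclo[2.2.1]hept-5-ene-2-carboxamide (exo Weinreb amide)
Conditions: MeONHMe·HCl (3 equiv), AlMe3 (3 equiv), CH2Cl2, −10 → 20 °C
Reagents that add atoms: N,O-dimethylhydroxylamine hydrochloride, CNOC.Cl
Why: Weinreb transamination of an N-acyl oxazolidinone with an aluminium amide attacks the exocyclic carbonyl, returns the auxiliary for reuse, forms no enolate so that C1 is untouched, and installs an alpha-branched tertiary amide whose C1–H is kinetically very hard to remove because of allylic 1,3-strain in its enolate.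

Step 4
Reactants: 7 exo Weinreb amide
Product: 9 6-exo-hydroxy-N-methoxy-N,5-endo-dimethyl-7-oxabicyclo[2.2.1]heptane-2-exo-carboxamide (C5–OH exo and C4–CH3 endo in target numbering), via exo C5 alkylborane 8 (not isolated)
Conditions: BH3·THF (1.1 equiv), THF, 0 °C; then NaOH, H2O2, H2O, 0 °C
Reagents that add atoms: hydrogen peroxide, OO
Why: In this Brown hydroboration–oxidation the strained trisubstituted alkene reacts far faster than the amide, boron goes to the less substituted C5 and is delivered syn from the convex exo face, and the stereoretentive oxidation leaves C5–OH exo and the C4 methyl group endo.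

Step 5
Reactants: 9 exo alcohol
Product: 10 N-methoxy-N,5-endo-dimethyl-6-oxo-7-oxabicyclo[2.2.1]heptane-2-exo-carboxamide (C5 ketone)
Conditions: Dess–Martin periodinane, CH2Cl2, 0 → 25 °C
Reagents that add atoms: none
Why: Dess–Martin oxidation of a secondary alcohol in a non-basic medium gives the beta-alkoxy ketone without premature elimination, and the C5 centre of step 4 is given up on purpose.

Step 6
Reactants: 10 C5 ketone
Product: 11 (1S,6S)-N-methoxy-N,4-dimethyl-5-oxo-6-(triethylsilyloxy)cyclohex-3-ene-1-carboxamide (C7 cis to C6–O)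
Conditions: Et3SiOTf (1.3 equiv), Et3N (2 equiv), CH2Cl2, 0 → 25 °C
Reagents that add atoms: triethylsilyl trifluoromethanesulfonate, CC[Si](CC)(CC)OS(=O)(=O)C(F)(F)F
Why: In this silyl-triflate/amine-induced beta-elimination of a 7-oxanorbornan-2-one the ketone can enolise only towards C4 because C6 is a bridgehead, the silylated bridge oxygen leaves from C3, and the oxygen stays on C6 as its TES ether with the configuration fixed in step 2, while the alpha-branched amide resists enolisation.

Step 7
Reactants: 11 enone
Product: 12 (1S,5R,6S)-5-hydroxy-N-methoxy-N,4-dimethyl-6-(triethylsilyloxy)cyclohex-3-ene-1-carboxamide (all-cis at C1/C5/C6)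
Conditions: NaBH4, CeCl3·7H2O, MeOH, −78 °C
Reagents that add atoms: none
Why: In this Luche 1,2-reduction the C1 substituent is equatorial, so the cis C6–OTES group stands axial on the top face, hydride adds axially from the bottom face anti to it, and C5–OH appears on the top face cis to C6–O.

Step 8
Reactants: 12 allylic alcohol
Product: 13 (1S,5R,6S)-5-(tert-butyldimethylsilyloxy)-N-methoxy-N,4-dimethyl-6-(triethylsilyloxy)cyclohex-3-ene-1-carboxamide
Conditions: t-BuMe2SiOTf, 2,6-lutidine, CH2Cl2, −78 → 0 °C
Reagents that add atoms: tert-butyldimethylsilyl trifluoromethanesulfonate, CC(C)(C)[Si](C)(C)OS(=O)(=O)C(F)(F)F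
Why: Silylation of a hindered secondary alcohol with a silyl triflate and a non-nucleophilic base is routine and avoids alkoxide-mediated silyl migration, and TBS is chosen because it outlasts the C6 TES ether under buffered fluoride.

Step 9
Reactants: 13 bis-silyl Weinreb amide
Product: 15 1-[(1S,5R,6S)-5-(tert-butyldimethylsilyloxy)-4-methyl-6-(triethylsilyloxy)cyclohex-3-en-1-yl]ethanone, via chelated tetrahedral magnesium adduct 14 (not isolated)
Conditions: MeMgBr (2 equiv), THF, −20 → 0 °C
Reagents that add atoms: methylmagnesium bromide, C[Mg]Br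
Why: In the Weinreb ketone synthesis the chelated adduct 14 persists until the quench, so that addition stops at the methyl ketone, and the low temperature spares C1–H and the beta-silyloxy group.

Step 10
Reactants: 15 methyl ketone
Product: 17 1-[(1S,5R,6S)-5-(tert-butyldimethylsilyloxy)-4-methyl-6-(triethylsilyloxy)cyclohex-3-en-1-yl]ethenyl trifluoromethanesulfonate, via terminal potassium enolate 16 (not isolated)
Conditions: KN(SiMe3)2 (1.2 equiv), THF, −78 °C (15 added to the base); then N-(5-chloropyridin-2-yl)bis(trifluoromethanesulfonimide), −78 °C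
Reagents that add atoms: N-(5-chloropyridin-2-yl)bis(trifluoromethanesulfonimide), O=S(=O)(C(F)(F)F)N(c1ccc(Cl)cn1)S(=O)(=O)C(F)(F)F
Why: Kinetic deprotonation of an alpha-branched methyl ketone by a bulky amide base takes place at the methyl group, and O-sulfonylation of that terminal enolate gives the 1,1-disubstituted enol triflate without involving C1 or expelling the C6 silyloxy group.

Step 11
Reactants: 18 (S)-3-hydroxydihydrofuran-2(3H)-one ((S)-alpha-hydroxy-gamma-butyrolactone)
Product: 19 (S)-4-methylpentane-1,3,4-triol
Conditions: MeMgBr (4 equiv), THF, 0 → 25 °C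
Reagents that add atoms: methylmagnesium bromide, C[Mg]Br
Why: Double Grignard addition to the lactone carbonyl creates the C11 dimethyl carbinol, while C10 comes unchanged from the chiral pool because its hydroxyl is deprotonated first and the resulting alkoxide disfavours enolisation.

Step 12
Reactants: 19 triol
Product: 20 2-[(4S)-2,2,5,5-tetramethyl-1,3-dioxolan-4-yl]ethanol
Conditions: 2,2-dimethoxypropane, p-toluenesulfonic acid monohydrate (2 mol %), acetone, 25 °C
Reagents that add atoms: 2,2-dimethoxypropane, COC(C)(C)OC
Why: Acid-catalysed transketalisation under thermodynamic control favours the five-membered dioxolane across the secondary/tertiary 1,2-diol over the six-membered dioxane and leaves the primary alcohol free.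

Step 13
Reactants: 20 dioxolane alcohol
Product: 21 [(4S)-2,2,5,5-tetramethyl-1,3-dioxolan-4-yl]acetaldehyde
Conditions: Dess–Martin periodinane, CH2Cl2, 0 → 25 °C
Reagents that add atoms: none
Why: Dess–Martin oxidation of a primary alcohol stops at the aldehyde, and its non-basic medium avoids beta-elimination of the C10 oxygen.

Step 14
Reactants: 17 enol triflate; 21 aldehyde
Product: 23 allylic alcohol C7(=CH2)–C8H(OH)–C9H2–dioxolane on the ring of 17 (both C8 epimers), via alkenylchromium dichloride 22 (not isolated)
Conditions: CrCl2 (6 equiv), NiCl2 (2 mol %), 21 (2 equiv), DMF, 25 °C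
Reagents that add atoms: none
Why: In the Nozaki–Hiyama–Kishi reaction zerovalent nickel inserts into the C–OTf bond, transmetallation gives 22, which adds chemoselectively to the aldehyde in the presence of silyl ethers and the ketal to form C7–C8, and the C8 mixture does not matter because this centre is erased in step 15.

Step 15
Reactants: 23 allylic alcohols
Product: 24 C8 enone (alpha-methylene ketone; ring and dioxolane unchanged)
Conditions: Dess–Martin periodinane, CH2Cl2, 0 °C
Reagents that add atoms: none
Why: Dess–Martin oxidation converges both C8 epimers on one enone under conditions too mild to move the exocyclic double bond towards C1 or to eliminate the C10 oxygen.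

Step 16
Reactants: 24 enone
Product: 25 (8S)-allylic alcohol (1R,5R,6S,8S,10S in target numbering)
Conditions: (3aR)-1-methyl-3,3-diphenyltetrahydro-1H,3H-pyrrolo[1,2-c][1,3,2]oxazaborole (0.5 equiv), catecholborane (2 equiv), PhMe, −78 °C
Reagents that add atoms: none
Why: In this Corey–Bakshi–Shibata reduction the alpha-branched alkenyl group acts as the large and C9H2 as the small ketone substituent, so the (R)-oxazaborolidine delivers hydride to the face that gives (8S) under reagent control, and catecholborane at low temperature does not hydroborate the alkenes.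

Step 17
Reactants: 25 (8S)-allylic alcohol
Product: 26 C6,C8-diol (C5–OTBS and dioxolane retained)
Conditions: HF·pyridine, pyridine, THF, 0 °C
Reagents that add atoms: none
Why: Selective fluoride cleavage of a TES ether beside a TBS ether rests on their large difference in lability, and the pyridine buffer keeps the ketal and the allylic alcohol intact.

Step 18
Reactants: 26 C6,C8-diol; 27 angelic acid ((Z)-2-methylbut-2-enoic acid)
Product: 29 C6,C8-bis-angelate (C5–OTBS and dioxolane retained), via angelic 2,4,6-trichlorobenzoic anhydride 28 (not isolated)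
Conditions: 27 (6 equiv), 2,4,6-trichlorobenzoyl chloride, Et3N, PhMe, 25 °C; then 26, 80 °C
Reagents that add atoms: none
Why: Yamaguchi-type esterification with the preformed mixed anhydride and without a nucleophilic catalyst is the established way to angelates without Z to E isomerisation, and it acylates the only two free hydroxyls (C6 and C8) in one operation with retention at both carbinol carbons.

Step 19
Reactants: 29 bis-angelate
Product: 30 (1R,5R,6S,8S,10S)-C5,C10,C11-triol bis-angelate (the target lacking the oxirane oxygen)
Conditions: 48% aq HF, MeCN, 0 → 25 °C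
Reagents that add atoms: none
Why: Aqueous HF in acetonitrile cleaves the remaining silyl ether and hydrolyses the tetramethyldioxolane in one mildly acidic operation, a medium in which base-promoted acyl migration and angelate isomerisation are not expected.

Step 20
Reactants: 30 triol bis-angelate
Product: 31 CNP0189369.2
Conditions: VO(acac)2 (5 mol %), t-BuOOH (1.1 equiv, decane), CH2Cl2, 0 °C
Reagents that add atoms: tert-butyl hydroperoxide, CC(C)(C)OO
Why: In the vanadium-catalysed directed epoxidation of allylic alcohols the peroxide is delivered within the vanadate ester of C5–OH to the top face of the electron-rich C3=C4 bond, which sets C3 and C4 cis to C5–OH, while the C7 methylene next to an acyloxy group and the electron-poor angelates react much more slowly.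

## Compound list

1 | (R)-4-benzyloxazolidin-2-one | O=C1N[C@H](Cc2ccccc2)CO1 | starting material
2 | acryloyl chloride | C=CC(=O)Cl | starting material
3 | bromomagnesium salt of 1 (N–MgBr) | O=C1OC[C@@H](Cc2ccccc2)N1[Mg]Br | intermediate
4 | (R)-3-acryloyl-4-benzyloxazolidin-2-one | C=CC(=O)N1[C@H](Cc2ccccc2)COC1=O | intermediate
5 | 3-methylfuran | Cc1ccoc1 | starting material
6 | exo imide, (1R,2S,4R)-5-methyl-7-oxabicyclo[2.2.1]hept-5-ene-2-carbonyl on the (R)-auxiliary | O=C1OC[C@@H](Cc2ccccc2)N1C(=O)[C@H]1C[C@@H]2C(C)=C[C@H]1O2 | intermediate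
7 | (1R,2S,4R)-N-methoxy-N,5-dimethyl-7-oxabicyclo[2.2.1]hept-5-ene-2-carboxamide | CON(C)C(=O)[C@H]1C[C@@H]2C(C)=C[C@H]1O2 | intermediate
8 | exo C5 alkylborane (BH2 exo, CH3 endo) | CON(C)C(=O)[C@H]1C[C@@H]2[C@H](C)[C@@H](B)[C@H]1O2 | intermediate
9 | 6-exo-hydroxy-5-endo-methyl 2-exo Weinreb amide | CON(C)C(=O)[C@H]1C[C@@H]2[C@H](C)[C@@H](O)[C@H]1O2 | intermediate
10 | 5-endo-methyl-6-oxo 2-exo Weinreb amide | CON(C)C(=O)[C@H]1C[C@@H]2[C@H](C)C(=O)[C@H]1O2 | intermediate
11 | (1S,6S)-enone, C6–OTES cis to C7 | CON(C)C(=O)[C@H]1CC=C(C)C(=O)[C@H]1O[Si](CC)(CC)CC | intermediate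
12 | (1S,5R,6S)-allylic alcohol, all-cis | CON(C)C(=O)[C@H]1CC=C(C)[C@@H](O)[C@H]1O[Si](CC)(CC)CC | intermediate
13 | C5–OTBS, C6–OTES Weinreb amide | CON(C)C(=O)[C@H]1CC=C(C)[C@@H](O[Si](C)(C)C(C)(C)C)[C@H]1O[Si](CC)(CC)CC | intermediate
14 | chelated tetrahedral magnesium adduct (C7 configuration undefined) | CC(O[Mg]Br)(N(C)OC)[C@H]1CC=C(C)[C@@H](O[Si](C)(C)C(C)(C)C)[C@H]1O[Si](CC)(CC)CC | intermediate
15 | C7 methyl ketone | CC(=O)[C@H]1CC=C(C)[C@@H](O[Si](C)(C)C(C)(C)C)[C@H]1O[Si](CC)(CC)CC | intermediate
16 | terminal potassium enolate of 15 | [K+].C=C([O-])[C@H]1CC=C(C)[C@@H](O[Si](C)(C)C(C)(C)C)[C@H]1O[Si](CC)(CC)CC | intermediate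
17 | C7 enol triflate | C=C(OS(=O)(=O)C(F)(F)F)[C@H]1CC=C(C)[C@@H](O[Si](C)(C)C(C)(C)C)[C@H]1O[Si](CC)(CC)CC | intermediate
18 | (S)-3-hydroxydihydrofuran-2(3H)-one | O=C1OCC[C@@H]1O | starting material
19 | (S)-4-methylpentane-1,3,4-triol | OCC[C@H](O)C(C)(C)O | intermediate
20 | 2-[(4S)-2,2,5,5-tetramethyl-1,3-dioxolan-4-yl]ethanol | OCC[C@@H]1OC(C)(C)OC1(C)C | intermediate
21 | [(4S)-2,2,5,5-tetramethyl-1,3-dioxolan-4-yl]acetaldehyde | O=CC[C@@H]1OC(C)(C)OC1(C)C | intermediate
22 | alkenylchromium dichloride from 17 | C=C([Cr](Cl)Cl)[C@H]1CC=C(C)[C@@H](O[Si](C)(C)C(C)(C)C)[C@H]1O[Si](CC)(CC)CC | intermediate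
23 | coupled allylic alcohol, both C8 epimers | C=C(C(O)C[C@@H]2OC(C)(C)OC2(C)C)[C@H]1CC=C(C)[C@@H](O[Si](C)(C)C(C)(C)C)[C@H]1O[Si](CC)(CC)CC | intermediate
24 | C8 enone | C=C(C(=O)C[C@@H]2OC(C)(C)OC2(C)C)[C@H]1CC=C(C)[C@@H](O[Si](C)(C)C(C)(C)C)[C@H]1O[Si](CC)(CC)CC | intermediate
25 | (8S)-allylic alcohol | C=C([C@@H](O)C[C@@H]2OC(C)(C)OC2(C)C)[C@H]1CC=C(C)[C@@H](O[Si](C)(C)C(C)(C)C)[C@H]1O[Si](CC)(CC)CC | intermediate
26 | C6,C8-diol | C=C([C@@H](O)C[C@@H]2OC(C)(C)OC2(C)C)[C@H]1CC=C(C)[C@@H](O[Si](C)(C)C(C)(C)C)[C@H]1O | intermediate
27 | angelic acid | C/C=C(/C)C(=O)O | starting material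
28 | angelic 2,4,6-trichlorobenzoic anhydride | C/C=C(/C)C(=O)OC(=O)c1c(Cl)cc(Cl)cc1Cl | intermediate
29 | C6,C8-bis-angelate, C5–OTBS, C10/C11 acetonide | C=C([C@H](C[C@@H]2OC(C)(C)OC2(C)C)OC(=O)/C(C)=C\C)[C@H]1CC=C(C)[C@@H](O[Si](C)(C)C(C)(C)C)[C@H]1OC(=O)/C(C)=C\C | intermediate
30 | triol bis-angelate (C3=C4 alkene) | C=C([C@H](C[C@H](O)C(C)(C)O)OC(=O)/C(C)=C\C)[C@H]1CC=C(C)[C@@H](O)[C@H]1OC(=O)/C(C)=C\C | intermediate
31 | CNP0189369.2 | C=C([C@H](C[C@H](O)C(C)(C)O)OC(=O)/C(C)=C\C)[C@H]1C[C@H]2O[C@@]2(C)[C@@H](O)[C@H]1OC(=O)/C(C)=C\C | target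

## Step count and risks

Total step count: 20.
Longest linear sequence: 17 (steps 1–10 and 14–20). Steps 11–13 form the side branch.

**Step 2.**
- What may go wrong: the exo adducts themselves begin to revert, which erodes the kinetic 1,4- and facial preferences. Friedel–Crafts-type conjugate addition of the furan to 4 may compete, and cycloreversion may occur during isolation. Throughput per pass would then be low.
- Fallback (from 5, back at 7): absolute configuration is taken from a classical resolution instead of a covalent auxiliary. Compound 5 and methyl acrylate are combined under ZnI2, and the exo 1,4-adduct is separated as racemic methyl exo-5-methyl-7-oxabicyclo[2.2.1]hept-5-ene-2-carboxylate F1. LiOH in aqueous THF at 0 °C gives the racemic exo acid F2. Crystallisation with enantiopure 1-phenylethylamine gives the diastereomerically pure 1-phenylethylammonium (1R,2S,4R)-carboxylate F3; the amine enantiomer used is whichever makes this salt the less soluble. Acidification frees the (1R,2S,4R)-acid F4, and 1,1'-carbonyldiimidazole followed by MeONHMe·HCl leads to 7.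

**Step 18.**
- What may go wrong: acylation of the crowded axial C6–OH may stay incomplete, the angeloyl unit may isomerise from Z to E on prolonged heating, and silicon may migrate from O5 to O6.
- Fallback (from 26, back at 29): the Z-alkenes are built after acylation. Both hydroxyls are esterified with the small, non-isomerisable 2-[bis(2,2,2-trifluoroethoxy)phosphoryl]propanoic acid, using N-(3-dimethylaminopropyl)-N'-ethylcarbodiimide hydrochloride and 4-(dimethylamino)pyridine in CH2Cl2. This gives the bis(phosphonopropionate) F5. A double Still–Gennari olefination with acetaldehyde (KN(SiMe3)2, 18-crown-6, THF, −78 °C) then creates both (Z)-2-methylbut-2-enoates and gives 29.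

**Step 7.**
- What may go wrong: facial selectivity may be poor if the ring reacts through the conformer with equatorial C6–OTES, so that hydride arrives from the top face.
- Fallback (from 11, back at 12): the C5 centre is corrected by inversion instead of by direct reduction. The trans alcohol, the C5-epimeric (5S)-alcohol F6, is separated and subjected to Mitsunobu inversion (4-nitrobenzoic acid, PPh3, diisopropyl azodicarboxylate, PhMe). This gives the (5R)-4-nitrobenzoate F7, and brief methanolysis (K2CO3, MeOH, 0 °C) gives 12.

## Further compounds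

F1 | step 2 | racemic methyl exo-5-methyl-7-oxabicyclo[2.2.1]hept-5-ene-2-carboxylate | COC(=O)[C@H]1C[C@@H]2C(C)=C[C@H]1O2.COC(=O)[C@@H]1C[C@H]2C(C)=C[C@@H]1O2
F2 | step 2 | racemic exo-5-methyl-7-oxabicyclo[2.2.1]hept-5-ene-2-carboxylic acid | OC(=O)[C@H]1C[C@@H]2C(C)=C[C@H]1O2.OC(=O)[C@@H]1C[C@H]2C(C)=C[C@@H]1O2
F3 | step 2 | 1-phenylethylammonium (1R,2S,4R)-5-methyl-7-oxabicyclo[2.2.1]hept-5-ene-2-carboxylate (cation drawn without its configuration) | CC([NH3+])c1ccccc1.[O-]C(=O)[C@H]1C[C@@H]2C(C)=C[C@H]1O2
F4 | step 2 | (1R,2S,4R)-5-methyl-7-oxabicyclo[2.2.1]hept-5-ene-2-carboxylic acid | OC(=O)[C@H]1C[C@@H]2C(C)=C[C@H]1O2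
F5 | step 18 | C6,C8-bis{2-[bis(2,2,2-trifluoroethoxy)phosphoryl]propanoate} of 26 | C=C([C@H](C[C@@H]2OC(C)(C)OC2(C)C)OC(=O)C(C)P(=O)(OCC(F)(F)F)OCC(F)(F)F)[C@H]1CC=C(C)[C@@H](O[Si](C)(C)C(C)(C)C)[C@H]1OC(=O)C(C)P(=O)(OCC(F)(F)F)OCC(F)(F)F
F6 | step 7 | C5 epimer of 12 (C5–OH on the bottom face) | CON(C)C(=O)[C@H]1CC=C(C)[C@H](O)[C@H]1O[Si](CC)(CC)CC
F7 | step 7 | 4-nitrobenzoate of 12 (C5–O on the top face) | CON(C)C(=O)[C@H]1CC=C(C)[C@@H](OC(=O)c2ccc(cc2)[N+](=O)[O-])[C@H]1O[Si](CC)(CC)CC
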